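**Plan**

- Retrosynthesis: the five benzyl ethers come off last; both pyranone rings are opened at O1–C8a and O1''–C8a'' (double SNAr on 2-fluoroaryl ketones); C2–O and C2''–O are traced back to C–CHO (formate, Baeyer–Villiger) and the two formyl carbons are rejoined as a cis-alkene, giving a 3,6-diaryl-4,5-diaroylcyclohexene, which is cut at C2–C3 and C2''–C3'' by a retro-Diels–Alder step.
- Forward: the diene (steps 1–4) and the enedione (steps 5–8) are made separately; the cyclohexene closes in step 9; its two alkene carbons are excised in steps 11–13; the pyranone rings (ring C of unit A and of unit B) close together in step 14; hydrogenolysis ends the route.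
- Enabling feature: the contiguous tetrad C2–C3–C3''–C2'' carries aryl groups on C2 and C2'' and the carbonyl carbons C4 and C4'' on C3 and C3''. Unit A (4-methoxyphenyl) is 2,3-cis and unit B (4-hydroxyphenyl) is 2'',3''-trans. This is the aryl-cis/acyl-trans pattern of an (E,E)-diene plus (E)-enedione cycloadduct, in which one aryl is trans and the other cis to its neighbouring aroyl group.
- Stereochemistry: relative configuration comes from the stereospecific suprafacial cycloaddition; absolute configuration, and the choice of which aryl lies trans to its aroyl neighbour, come from a chiral boron Lewis acid and the electronic bias of the diene (pivalate versus benzyl ether); Baeyer–Villiger migration and SNAr both retain configuration at C2 and C2''.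

Key step: step 9

Assumption: one enantiomer of the oxazaborolidinium is taken to block the enone face whose shielding leads to 14; both enantiomers are equally accessible, and the sense of induction is to be established on the first adduct.

**Step 1**
Reactants: 1 4-hydroxybenzaldehyde
Product: 2 4-formylphenyl pivalate
Conditions: PivCl, Et3N, DMAP (cat.), CH2Cl2, 0 °C → rt
Reagents that add atoms: pivaloyl chloride CC(C)(C)C(=O)Cl
Why: DMAP-catalysed esterification of the phenol installs a base-robust, electron-poor acyloxy group that later marks this aryl ring as the weaker donor of the diene.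

**Step 2**
Reactants: 2 4-formylphenyl pivalate
Product: 3 (E)-4-(3-oxoprop-1-en-1-yl)phenyl pivalate (4-pivaloyloxycinnamaldehyde)
Conditions: Ph3P=CHCHO (1.05 equiv), toluene, 80 °C
Reagents that add atoms: (triphenylphosphoranylidene)acetaldehyde O=CC=P(c1ccccc1)(c1ccccc1)c1ccccc1
Why: Wittig olefination with the formyl-stabilised ylide should give the (E)-enal because the stabilised ylide adds reversibly, and the neutral conditions leave the pivalate untouched.

**Step 3**
Reactants: 4 1-(benzyloxy)-4-(chloromethyl)benzene
Product: 5 diethyl [4-(benzyloxy)benzyl]phosphonate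
Conditions: P(OEt)3 (neat), 140 °C
Reagents that add atoms: triethyl phosphite CCOP(OCC)OCC
Why: Michaelis–Arbuzov reaction, in which the phosphite displaces the benzylic chloride and the phosphonium intermediate loses chloroethane.

**Step 4**
Reactants: 3 (E)-4-(3-oxoprop-1-en-1-yl)phenyl pivalate; 5 diethyl [4-(benzyloxy)benzyl]phosphonate
Product: 6 (1E,3E)-1-(4-pivaloyloxyphenyl)-4-(4-benzyloxyphenyl)buta-1,3-diene
Conditions: KOtBu (1.05 equiv) added to 3 + 5, THF, −20 °C → rt
Reagents that add atoms: none
Why: Horner–Wadsworth–Emmons olefination of the semi-stabilised benzylic phosphonate anion should form the new alkene with (E) geometry under thermodynamic control, the existing (E)-alkene is carried through, and the hindered pivalate resists the base.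

**Step 5**
Reactants: 7 fumaryl chloride
Product: 8 (E)-N1,N4-dimethoxy-N1,N4-dimethylbut-2-enediamide
Conditions: MeNH(OMe)·HCl (2.2 equiv), pyridine (4.5 equiv), CH2Cl2, 0 °C → rt
Reagents that add atoms: N,O-dimethylhydroxylamine hydrochloride CNOC.Cl
Why: Acylation of the hydroxylamine by the diacid chloride gives the bis(N-methoxy-N-methyl amide) with the (E)-alkene unchanged.

**Step 6**
Reactants: 9 5-fluororesorcinol
Product: 10 1,3-bis(benzyloxy)-5-fluorobenzene
Conditions: BnBr (2.2 equiv), K2CO3, DMF, rt → 60 °C
Reagents that add atoms: benzyl bromide BrCc1ccccc1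
Why: Williamson etherification of both phenols.

**Step 7**
Reactants: 10 1,3-bis(benzyloxy)-5-fluorobenzene
Product: 11 1,5-bis(benzyloxy)-2-bromo-3-fluorobenzene
Conditions: NBS (1.0 equiv), MeCN, 0 °C → rt
Reagents that add atoms: N-bromosuccinimide O=C1CCC(=O)N1Br
Why: Electrophilic aromatic bromination should take the carbon that is para to one benzyloxy group and ortho to the other and to fluorine, the site between the two benzyloxy groups being more shielded, and it is chosen over direct lithiation of 10 because the site selectivity of that metalation would be uncertain.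

**Step 8**
Reactants: 11 1,5-bis(benzyloxy)-2-bromo-3-fluorobenzene (2.2 equiv); 8 (E)-N1,N4-dimethoxy-N1,N4-dimethylbut-2-enediamide
Product: 13 (E)-1,4-bis[2-fluoro-4,6-bis(benzyloxy)phenyl]but-2-ene-1,4-dione, via aryllithium 12 (not isolated)
Conditions: n-BuLi (1.0 equiv per 11), THF, −78 °C; then 8, −78 °C; 1 M HCl quench at −78 °C
Reagents that add atoms: none
Why: Bromine–lithium exchange at −78 °C should outrun benzylic deprotonation and loss of LiF, and each aryllithium adds once to an N-methoxy-N-methyl amide to give a chelated tetrahedral adduct that collapses to the ketone only on acidic work-up, so the (E)-enedione forms without over-addition.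

**Step 9**
Reactants: 6 (1E,3E)-1-(4-pivaloyloxyphenyl)-4-(4-benzyloxyphenyl)buta-1,3-diene; 13 (E)-1,4-bis[2-fluoro-4,6-bis(benzyloxy)phenyl]but-2-ene-1,4-dione
Product: 14 [(1R,2R,3R,6S)-3-[4-(benzyloxy)phenyl]-6-[4-(pivaloyloxy)phenyl]cyclohex-4-ene-1,2-diyl]bis{[2-fluoro-4,6-bis(benzyloxy)phenyl]methanone} (aryl groups cis to each other, aroyl groups trans; the pivaloyloxyphenyl group trans and the benzyloxyphenyl group cis to the adjacent aroyl group)
Conditions: 3,3-diphenyl-1-(o-tolyl)hexahydropyrrolo[1,2-c][1,3,2]oxazaborole·HNTf2 (20 mol%, the enantiomer that gives 14), CH2Cl2, −78 → −20 °C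
Reagents that add atoms: none
Why: Proposed new method: the closest known reactions are the Lewis-acid-promoted Diels–Alder addition of (E)-1,2-diaroylethylenes to 1,3-dienes and the oxazaborolidinium-catalysed enantioselective Diels–Alder reaction of acyclic enones and fumarates, which this step combines on a 1,4-diaryl diene; one carbonyl of the C2-symmetric enedione 13 (its carbonyls are homotopic, so it does not matter which carbonyl binds) coordinates to boron, the catalyst blocks one face of the activated enone, and the s-cis diene adds to the open face in a concerted, asynchronous, suprafacial [4+2] cycloaddition. The cyclohexene is closed by this intermolecular [4πs+2πs] union, both σ-bonds (the future C2–C3 and C2''–C3'') forming in one step. The cis relation of the two aryl-bearing carbons follows stereospecifically from the (E,E)-diene and the trans relation of the two aroyl-bearing carbons from the (E)-alkene. The absolute configuration of all four centres is set by the catalyst-controlled face together with endo placement of the boron-bound aroyl group (secondary overlap with the activated carbonyl). The step also needs regioselection, that is, which aryl ends up next to the exo aroyl group: bonding is most advanced at the carbon β to the bound carbonyl, and the diene terminus carrying the weakly donating 4-pivaloyloxyphenyl group is the more nucleophilic one because the 4-benzyloxyphenyl group at the far terminus stabilises the developing positive charge, so the pivaloyloxyphenyl group becomes trans and the benzyloxyphenyl group cis to the adjacent aroyl group.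

**Step 10**
Reactants: 14 the pivalate cycloadduct
Product: 16 [(1R,2R,3R,6S)-3-[4-(benzyloxy)phenyl]-6-(4-methoxyphenyl)cyclohex-4-ene-1,2-diyl]bis{[2-fluoro-4,6-bis(benzyloxy)phenyl]methanone}, via phenol 15 (not isolated)
Conditions: K2CO3, MeOH–THF, rt; concentrate; then MeI, K2CO3, DMF, rt
Reagents that add atoms: iodomethane CI
Why: Base-catalysed methanolysis of the aryl ester (phenoxide leaving group) followed by Williamson O-methylation of the phenoxide; the two α-aroyl C–H centres are tertiary and would give very congested tetrasubstituted enolates, so they are not expected to epimerise under carbonate at room temperature.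

**Step 11**
Reactants: 16 the 4-methoxyphenyl cycloadduct
Product: 18 (2R,3R,4R,5S)-3,4-bis[2-fluoro-4,6-bis(benzyloxy)benzoyl]-2-[4-(benzyloxy)phenyl]-5-(4-methoxyphenyl)hexanedial, via ozonide 17 (not isolated)
Conditions: O3, CH2Cl2, −78 °C (Sudan Red 7B end-point); then PPh3, −78 °C → rt; used crude
Reagents that add atoms: ozone [O-][O+]=O
Why: Ozonolysis (1,3-dipolar cycloaddition of ozone to the only C=C bond, cycloreversion and recombination to the ozonide) followed by PPh3 reduction should give the dialdehyde under neutral conditions, so the two α-aryl aldehyde centres are not enolised, and the dye marks the end-point before the electron-rich rings are attacked.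

**Step 12**
Reactants: 18 the dialdehyde
Product: 19 (1R,2S,3S,4S)-2,3-bis[2-fluoro-4,6-bis(benzyloxy)benzoyl]-1-[4-(benzyloxy)phenyl]-4-(4-methoxyphenyl)butane-1,4-diyl diformate
Conditions: mCPBA (2.2 equiv), CH2Cl2, 0 °C
Reagents that add atoms: 3-chloroperoxybenzoic acid O=C(OO)c1cccc(Cl)c1
Why: Baeyer–Villiger oxidation, in which the secondary benzylic carbon of each peracid adduct migrates to oxygen in preference to hydride and with retention of configuration, while the hindered diaroyl ketones should react much more slowly.

**Step 13**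
Reactants: 19 the bis-formate
Product: 20 (1R,2S,3S,4S)-2,3-bis[2-fluoro-4,6-bis(benzyloxy)benzoyl]-1-[4-(benzyloxy)phenyl]-4-(4-methoxyphenyl)butane-1,4-diol
Conditions: KHCO3 (0.2 equiv), MeOH–THF, 0 °C
Reagents that add atoms: none
Why: Formates undergo base-catalysed transesterification far faster than other esters, so catalytic bicarbonate in methanol should free both benzylic alcohols at a basicity too low for retro-aldol cleavage or dehydration of the β-hydroxy ketones (any five-membered lactol formed with a γ-ketone reopens in the next step).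

**Step 14**
Reactants: 20 the diol
Product: 21 (2S,3S,2''R,3''S)-5,5'',7,7''-tetrakis(benzyloxy)-2''-[4-(benzyloxy)phenyl]-2-(4-methoxyphenyl)-[3,3''-bichromane]-4,4''-dione
Conditions: KN(SiMe3)2 (2.05 equiv), THF, −78 → 0 °C; pH 7 phosphate buffer
Reagents that add atoms: none
Why: Double intramolecular SNAr (addition–elimination): each potassium alkoxide attacks the fluorine-bearing carbon ortho to its β-carbonyl through a six-membered transition state, the carbinol C–O bonds are untouched so C2 and C2'' keep their configuration, the benzyloxy groups are meta to the site of attack and do not deactivate it, and two equivalents of base at low temperature leave none to epimerise C3 of the cis unit.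

**Step 15**
Reactants: 21 the pentabenzyl biflavanone
Product: 22 (2S,3S,2''R,3''S)-5,5'',7,7''-tetrahydroxy-2''-(4-hydroxyphenyl)-2-(4-methoxyphenyl)-[3,3''-bichromane]-4,4''-dione (CNP0196568.4)
Conditions: H2 (1 atm), 10% Pd/C, EtOAc–MeOH, rt
Reagents that add atoms: none
Why: Hydrogenolysis of the five aryl benzyl ethers over palladium is standard for benzylated flavanones and, being neutral, should leave the C4 ketones, the cyclic benzylic C2–O bonds, the methyl ether and the base-sensitive 2,3-cis unit untouched.

**Compound list**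

1 | 4-hydroxybenzaldehyde | O=Cc1ccc(O)cc1 | starting material
2 | 4-formylphenyl pivalate | CC(C)(C)C(=O)Oc1ccc(C=O)cc1 | intermediate
3 | (E)-4-(3-oxoprop-1-en-1-yl)phenyl pivalate | CC(C)(C)C(=O)Oc1ccc(/C=C/C=O)cc1 | intermediate
4 | 1-(benzyloxy)-4-(chloromethyl)benzene | ClCc1ccc(OCc2ccccc2)cc1 | starting material
5 | diethyl [4-(benzyloxy)benzyl]phosphonate | CCOP(=O)(Cc1ccc(OCc2ccccc2)cc1)OCC | intermediate
6 | (1E,3E)-1-(4-pivaloyloxyphenyl)-4-(4-benzyloxyphenyl)buta-1,3-diene | CC(C)(C)C(=O)Oc1ccc(/C=C/C=C/c2ccc(OCc3ccccc3)cc2)cc1 | intermediate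
7 | fumaryl chloride | O=C(Cl)/C=C/C(=O)Cl | starting material
8 | (E)-N1,N4-dimethoxy-N1,N4-dimethylbut-2-enediamide | CON(C)C(=O)/C=C/C(=O)N(C)OC | intermediate
9 | 5-fluororesorcinol | Oc1cc(O)cc(F)c1 | starting material
10 | 1,3-bis(benzyloxy)-5-fluorobenzene | Fc1cc(OCc2ccccc2)cc(OCc2ccccc2)c1 | intermediate
11 | 1,5-bis(benzyloxy)-2-bromo-3-fluorobenzene | Fc1cc(OCc2ccccc2)cc(OCc2ccccc2)c1Br | intermediate
12 | [2-fluoro-4,6-bis(benzyloxy)phenyl]lithium (not isolated) | [Li]c1c(F)cc(OCc2ccccc2)cc1OCc1ccccc1 | intermediate
13 | (E)-1,4-bis[2-fluoro-4,6-bis(benzyloxy)phenyl]but-2-ene-1,4-dione | O=C(/C=C/C(=O)c1c(F)cc(OCc2ccccc2)cc1OCc1ccccc1)c1c(F)cc(OCc2ccccc2)cc1OCc1ccccc1 | intermediate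
14 | (1R,2R,3R,6S)-3-(4-benzyloxyphenyl)-6-(4-pivaloyloxyphenyl)-1,2-bis[2-fluoro-4,6-bis(benzyloxy)benzoyl]cyclohex-4-ene | CC(C)(C)C(=O)Oc1ccc([C@H]2C=C[C@@H](c3ccc(OCc4ccccc4)cc3)[C@@H](C(=O)c3c(F)cc(OCc4ccccc4)cc3OCc3ccccc3)[C@@H]2C(=O)c2c(F)cc(OCc3ccccc3)cc2OCc2ccccc2)cc1 | intermediate
15 | 4-hydroxyphenyl analogue of 14 (phenol, not isolated) | Oc1ccc([C@H]2C=C[C@@H](c3ccc(OCc4ccccc4)cc3)[C@@H](C(=O)c3c(F)cc(OCc4ccccc4)cc3OCc3ccccc3)[C@@H]2C(=O)c2c(F)cc(OCc3ccccc3)cc2OCc2ccccc2)cc1 | intermediate
16 | (1R,2R,3R,6S)-3-(4-benzyloxyphenyl)-6-(4-methoxyphenyl)-1,2-bis[2-fluoro-4,6-bis(benzyloxy)benzoyl]cyclohex-4-ene | COc1ccc([C@H]2C=C[C@@H](c3ccc(OCc4ccccc4)cc3)[C@@H](C(=O)c3c(F)cc(OCc4ccccc4)cc3OCc3ccccc3)[C@@H]2C(=O)c2c(F)cc(OCc3ccccc3)cc2OCc2ccccc2)cc1 | intermediate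
17 | ozonide of 16 (1,2,4-trioxolane bridging the two former alkene carbons, mixture at these two carbons, not isolated) | COc1ccc([C@H]2C3OOC(O3)[C@@H](c3ccc(OCc4ccccc4)cc3)[C@@H](C(=O)c3c(F)cc(OCc4ccccc4)cc3OCc3ccccc3)[C@@H]2C(=O)c2c(F)cc(OCc3ccccc3)cc2OCc2ccccc2)cc1 | intermediate
18 | (2R,3R,4R,5S)-3,4-bis[2-fluoro-4,6-bis(benzyloxy)benzoyl]-2-(4-benzyloxyphenyl)-5-(4-methoxyphenyl)hexanedial | COc1ccc([C@@H](C=O)[C@@H](C(=O)c2c(F)cc(OCc3ccccc3)cc2OCc2ccccc2)[C@H](C(=O)c2c(F)cc(OCc3ccccc3)cc2OCc2ccccc2)[C@@H](C=O)c2ccc(OCc3ccccc3)cc2)cc1 | intermediate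
19 | (1R,2S,3S,4S)-2,3-bis[2-fluoro-4,6-bis(benzyloxy)benzoyl]-1-(4-benzyloxyphenyl)-4-(4-methoxyphenyl)butane-1,4-diyl diformate | COc1ccc([C@@H](OC=O)[C@@H](C(=O)c2c(F)cc(OCc3ccccc3)cc2OCc2ccccc2)[C@H](C(=O)c2c(F)cc(OCc3ccccc3)cc2OCc2ccccc2)[C@@H](OC=O)c2ccc(OCc3ccccc3)cc2)cc1 | intermediate
20 | (1R,2S,3S,4S)-2,3-bis[2-fluoro-4,6-bis(benzyloxy)benzoyl]-1-(4-benzyloxyphenyl)-4-(4-methoxyphenyl)butane-1,4-diol | COc1ccc([C@@H](O)[C@@H](C(=O)c2c(F)cc(OCc3ccccc3)cc2OCc2ccccc2)[C@H](C(=O)c2c(F)cc(OCc3ccccc3)cc2OCc2ccccc2)[C@@H](O)c2ccc(OCc3ccccc3)cc2)cc1 | intermediate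
21 | (2S,3S,2''R,3''S)-5,5'',7,7''-tetrakis(benzyloxy)-2''-(4-benzyloxyphenyl)-2-(4-methoxyphenyl)-[3,3''-bichromane]-4,4''-dione | COc1ccc([C@H]2Oc3cc(OCc4ccccc4)cc(OCc4ccccc4)c3C(=O)[C@H]2[C@@H]2C(=O)c3c(OCc4ccccc4)cc(OCc4ccccc4)cc3O[C@H]2c2ccc(OCc3ccccc3)cc2)cc1 | intermediate
22 | (2S,3S,2''R,3''S)-5,5'',7,7''-tetrahydroxy-2''-(4-hydroxyphenyl)-2-(4-methoxyphenyl)-[3,3''-bichromane]-4,4''-dione | COc1ccc([C@H]2Oc3cc(O)cc(O)c3C(=O)[C@H]2[C@@H]2C(=O)c3c(O)cc(O)cc3O[C@H]2c2ccc(O)cc2)cc1 | target

**Totals**

Total step count: 15.
Longest linear sequence: 10 steps (from 9 through steps 6–8 and 9–15; equally from 1 through steps 1, 2, 4 and 9–15).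

**Steps most likely to fail**

Step 9 (the proposed new method). The hindered diaryl diene may add slowly, so that acid-induced oligomerisation of the electron-rich diene or a stepwise cationic pathway erodes the stereospecificity. The electronic bias between the two diene termini may be too small for clean regioselection, and facial discrimination by the catalyst may be modest. The fallback uses known chemistry and sets out from 6 and 13. The cycloaddition is promoted by an achiral Lewis acid (Me2AlCl, CH2Cl2, low temperature), the established racemic reaction of diaroylethylenes with dienes. It should give racemic 14, that is, 14 together with its mirror image, the (1S,2S,3S,6R)-cycloadduct F1. Any regioisomeric diastereomer is removed on silica, and preparative chromatography on a chiral stationary phase separates 14 from F1. The route is rejoined at 14.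

Step 14. The potassium aldolate may fragment by retro-aldol cleavage, or C3 of the 2,3-cis unit may epimerise after closure, if ring closure on the twisted aryl ketone is slow. The fallback sets out from 20. Both hydroxyl groups are capped (TMSCl, imidazole, CH2Cl2) to give the bis(trimethylsilyl) ether F2. A catalytic amount of anhydrous fluoride (CsF or tetrabutylammonium difluorotriphenylsilicate, DMF, rt) then unmasks each alkoxide only transiently next to its aryl fluoride. The fluoride expelled in each SNAr event carries the desilylation forward, so no stoichiometric base and no standing concentration of aldolate is present. Closure of both pyranone rings returns to 21.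

Step 11. Ozone may over-oxidise the electron-rich rings and benzylic ethers in competition with the hindered ring alkene, and the labile bis(α-aryl aldehyde) may lose configuration during work-up. The fallback sets out from 16. Catalytic OsO4 with N-methylmorpholine N-oxide in acetone–water should dihydroxylate the alkene on the face opposite the two allylic aryl groups to give the cis-cyclohexane-1,2-diol F3, which is stable and can be purified. Pb(OAc)4 in CH2Cl2 at 0 °C then cleaves the glycol under anhydrous, neutral conditions, and the filtrate is 18, taken directly into step 12.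

**Further compounds**

F1 | step 9 | (1S,2S,3S,6R)-enantiomer of cycloadduct 14 | CC(C)(C)C(=O)Oc1ccc([C@@H]2C=C[C@H](c3ccc(OCc4ccccc4)cc3)[C@H](C(=O)c3c(F)cc(OCc4ccccc4)cc3OCc3ccccc3)[C@H]2C(=O)c2c(F)cc(OCc3ccccc3)cc2OCc2ccccc2)cc1
F2 | step 14 | bis(trimethylsilyl) ether of diol 20 | COc1ccc([C@@H](O[Si](C)(C)C)[C@@H](C(=O)c2c(F)cc(OCc3ccccc3)cc2OCc2ccccc2)[C@H](C(=O)c2c(F)cc(OCc3ccccc3)cc2OCc2ccccc2)[C@@H](O[Si](C)(C)C)c2ccc(OCc3ccccc3)cc2)cc1
F3 | step 11 | cis-cyclohexane-1,2-diol from 16 (both hydroxyl groups anti to the flanking aryl groups) | COc1ccc([C@H]2[C@H](O)[C@H](O)[C@@H](c3ccc(OCc4ccccc4)cc3)[C@@H](C(=O)c3c(F)cc(OCc4ccccc4)cc3OCc3ccccc3)[C@@H]2C(=O)c2c(F)cc(OCc3ccccc3)cc2OCc2ccccc2)cc1
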